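The flask is asked how steeply its rate of making J answers the charge of L at a fixed conversion, 50% of E and Q together, and not at a fixed time.

all flasks: E 20 mM; Q 20 mM; L 15 mol%

| run | G | remark |
|---|---|---|
| gamma | 1 equiv | the very flask that is asked about, followed so far |
| theta | 0.67 equiv | run made earlier |
| flask | 1.00 equiv |  |

| gamma: time / h | gamma: J / % | theta: time / h | theta: J / % |
|---|---|---|---|
| 0.250 | 1.5 | 2.50 | 1.4 |
| 0.500 | 0.8 | 5.00 | 10.6 |
| 1.33 | 4.7 | 8.00 | 14.8 |
| 3.00 | 8.0 | 10.0 | 16.0 |

(each reading ± 1 percentage point)

1. apparent order in L when 50% of the E and Q together are converted (percent change of the rate of making J for one percent more L charged)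

- L is single-handed; E and Q are mirror images of each other, charged as a racemate, each of them at the stated concentration
- no earlier run changes the charge of L; that part of a forecast is a guess
- what is bound to the catalyst counts as converted

Of the given numbers, the scatter of 1 percentage point enters the rate scale read from the runs, and so shifts when the point comes, while the balance below holds at the point whenever it comes. The equivalents of G matter a great deal. The flask holds 20.0 mM of G, the limiting reagent, and the point asks for 20.0 mM of E and Q converted. Bound material counts as converted, so if each product takes one G, the G left at the point equals the bound catalyst. The theta run's 0.67 equiv of G and its L allow at most 41.0% conversion, so that run has no such point.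

The loading then matters directly. The remainder ceiling, the charge of L over the charge of G, 15.0%, bounds [G] at the point as a share of its own charge. If J comes from G meeting bound catalyst, the rate there carries the charge of L twice, once in [G] and once in the bound form. The reckoning made here therefore gives an order near 2, lowered if the bound share of the catalyst falls as more L is charged.

The forecast gives 1, which differs from this reckoning. “With a simple catalytic turnover, the rate at a fixed conversion scales about linearly with L.”

The flask gives 1.7, with 51.0% of the catalyst standing as L at the point, reached after 44.0 h.

L + E ⇌ X (K = 120 L mol⁻¹, k = 360 L mol⁻¹ h⁻¹); L + Q ⇌ Z (K = 24.0 L mol⁻¹, k = 710 L mol⁻¹ h⁻¹); G + X → L + J (k = 44.0 L mol⁻¹ h⁻¹); G + Z → L + D (k = 19.0 L mol⁻¹ h⁻¹); E ⇌ Q (k = 0.00480 h⁻¹) The remainder ceiling is thus filled to 49.0%, and G stands at 7.35% of its own charge, or 1.47 mM. The rate of making J there is 0.0600 mM h⁻¹, and with the rate constant 44 L mol⁻¹ h⁻¹ this remainder of G requires [X] = 0.928 mM.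

Readings and results come from a simulation with constants of no real substance.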